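The chromane-2,4-dione is disconnected at the aryl–ketone bond C4–C4a. The precursor is an open-chain, enantiopure 2-iodophenyl α-cyano ester in which the O1–C2 ester link already exists, C4 is still a nitrile carbon, and the quaternary C3, set by an organocatalytic Michael addition to acrolein, carries the farnesyl group and a masked 3-oxopropyl arm. A nickel-catalysed reductive 6-exo-dig addition of C4a to the nitrile then closes the pyranone ring and, after hydrolysis, gives the C4 ketone with C3 intact. The step exploits the ortho placement of O1 and the C4 acyl carbon on the benzo ring and the non-enolisable C3. The diynone arm is joined last by thioester–alkyne coupling.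

Key step: step 5

Remark: ring atoms are numbered as in chromane-2,4-dione (O1, C2, C3, C4, C4a, C8a). The sense of induction in the two catalyst-controlled steps (3 and 11) is assigned by analogy; the pseudoenantiomeric cupreine-derived catalyst or (S,S)-ProPhenol is used instead if a first run shows the opposite sense.

Step 1
Reactants: 1 cyanoacetic acid; 2 2-iodophenol
Product: 3 2-iodophenyl cyanoacetate
Conditions: DCC, CH2Cl2, 0 °C to rt
Reagents that add atoms: none
Why: Carbodiimide (Steglich-type) esterification, in which the acidic cyanoacetic acid is activated as its O-acylisourea and captured by the phenol; no stereocenter is involved.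

Step 2
Reactants: 3 2-iodophenyl cyanoacetate; 4 (2E,6E)-farnesyl bromide
Product: 5 2-iodophenyl (4E,8E)-2-cyano-5,9,13-trimethyltetradeca-4,8,12-trienoate (racemic, enolisable at C2)
Conditions: K2CO3, MeCN, rt; the cyanoacetate is used in 2.5-fold excess and the surplus is recovered
Reagents that add atoms: none
Why: SN2 C-alkylation of the doubly activated methylene by the primary allylic bromide should proceed without allylic transposition or loss of E,E geometry, and the excess of 3 suppresses dialkylation.

Step 3
Reactants: 5 2-iodophenyl (4E,8E)-2-cyano-5,9,13-trimethyltetradeca-4,8,12-trienoate; 6 acrolein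
Product: 7 2-iodophenyl (2S,4E,8E)-2-cyano-5,9,13-trimethyl-2-(3-oxopropyl)tetradeca-4,8,12-trienoate
Conditions: 9-O-(9-phenanthryl)cupreidine (10 mol %), CH2Cl2, −25 °C
Reagents that add atoms: none
Why: Enantioselective organocatalytic Michael addition of an α-substituted α-cyano ester to acrolein, a pure addition in which all atoms of both partners end up in the product, where the bifunctional cinchona catalyst (quinuclidine base, 6'-OH hydrogen-bond donor) holds the cyano-ester enolate and the enal in a defined ion pair, so that one enolate face is alkylated and the quaternary (S) centre is set under catalyst control.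

Step 4
Reactants: 7 2-iodophenyl (2S,4E,8E)-2-cyano-5,9,13-trimethyl-2-(3-oxopropyl)tetradeca-4,8,12-trienoate
Product: 8 2-iodophenyl (2S,4E,8E)-2-cyano-2-(3,3-dimethoxypropyl)-5,9,13-trimethyltetradeca-4,8,12-trienoate
Conditions: HC(OMe)3 (5 equiv), PPTS (5 mol %), CH2Cl2, rt
Reagents that add atoms: trimethyl orthoformate, COC(OC)OC
Why: Mild acid-catalysed acetalisation with the orthoformate as methoxy donor and water scavenger masks the aldehyde against arylnickel addition and aldol chemistry in the next step, while the hindered aryl ester and the quaternary centre are untouched.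

Step 5
Reactants: 8 2-iodophenyl (2S,4E,8E)-2-cyano-2-(3,3-dimethoxypropyl)-5,9,13-trimethyltetradeca-4,8,12-trienoate
Product: 10 3-[(3S)-2,4-dioxo-3-[(2E,6E)-3,7,11-trimethyldodeca-2,6,10-trien-1-yl]-3,4-dihydro-2H-chromen-3-yl]propanal, via cyclic ketimine acetal 9 (not isolated)
Conditions: NiBr2(dppe) (10 mol %), Zn dust (2 equiv), H2O (2 equiv), 1,4-dioxane, 80 °C; then 1 M HCl, THF, rt
Reagents that add atoms: water, O
Why: Zn reduces NiBr2(dppe) to zerovalent nickel, which inserts into the C–I bond of 8; the arylnickel intermediate then adds across the C≡N bond in a 6-exo-dig migratory insertion that joins C4a to C4 and closes the pyranone ring (ring B) as an N-nickel ketimide, and water protonates it to ketimine 9 while Zn returns the nickel to the cycle. The closest known reaction type is the nickel-catalysed reductive addition of aryl iodides to nitriles, with the intramolecular carbopalladation of 2-iodoaryl nitriles to benzo-fused ketones as its palladium counterpart. Dilute HCl in the work-up hydrolyses the ketimine to the C4 ketone and the dimethyl acetal to the aldehyde. No stereocenter is formed: C3 is quaternary and cannot enolise, and since only the nitrile carbon can become C4 while the ester carbon remains C2, the (S) configuration set in step 3 is carried into the ring unchanged. The step needs chemoselectivity for nitrile insertion over protodeiodination, attack on the aryl ester and Heck-type addition to the farnesyl alkenes; the six-membered exo geometry, the Thorpe–Ingold effect of the fully substituted C3 and the lack of any α-hydrogen secure it.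

Step 6
Reactants: 10 3-[(3S)-2,4-dioxo-3-[(2E,6E)-3,7,11-trimethyldodeca-2,6,10-trien-1-yl]-3,4-dihydro-2H-chromen-3-yl]propanal
Product: 11 3-[(3S)-2,4-dioxo-3-[(2E,6E)-3,7,11-trimethyldodeca-2,6,10-trien-1-yl]-3,4-dihydro-2H-chromen-3-yl]propanoic acid
Conditions: NaClO2, NaH2PO4, 2-methyl-2-butene (large excess), t-BuOH–H2O, 0 °C to rt
Reagents that add atoms: sodium chlorite, [Na+].[O-]Cl=O
Why: Pinnick oxidation converts the aldehyde to the acid at about pH 4, where the aryl lactone and ketone are inert, and the large excess of 2-methyl-2-butene intercepts HOCl before it can reach the farnesyl alkenes.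

Step 7
Reactants: 11 3-[(3S)-2,4-dioxo-3-[(2E,6E)-3,7,11-trimethyldodeca-2,6,10-trien-1-yl]-3,4-dihydro-2H-chromen-3-yl]propanoic acid
Product: 12 S-ethyl 3-[(3S)-2,4-dioxo-3-[(2E,6E)-3,7,11-trimethyldodeca-2,6,10-trien-1-yl]-3,4-dihydro-2H-chromen-3-yl]propanethioate
Conditions: EtSH (1.2 equiv), EDC·HCl, DMAP (cat.), CH2Cl2, 0 °C
Reagents that add atoms: ethanethiol, CCS
Why: Steglich thioesterification of the unhindered side-chain acid should be much faster than thiolysis of the lactone, which is shielded by the adjacent quaternary carbon.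

Step 8
Reactants: 13 dec-2-yn-1-ol
Product: 14 (2Z)-dec-2-en-1-ol
Conditions: H2 (1 atm), Pd/CaCO3 poisoned with Pb(OAc)2, quinoline, EtOAc, rt
Reagents that add atoms: none
Why: Lindlar semihydrogenation delivers both hydrogens to one face of the alkyne on the poisoned palladium surface and stops at the Z-alkene.

Step 9
Reactants: 14 (2Z)-dec-2-en-1-ol
Product: 15 (2Z)-dec-2-enal
Conditions: Dess–Martin periodinane, NaHCO3, CH2Cl2, 0 °C
Reagents that add atoms: none
Why: Buffered Dess–Martin oxidation at low temperature gives the enal without the acid or base that would isomerise the Z-alkene, and the aldehyde is used at once.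

Step 10
Reactants: 16 1,4-bis(trimethylsilyl)buta-1,3-diyne
Product: 18 buta-1,3-diyn-1-yl(trimethyl)silane, via lithium diynide 17 (not isolated)
Conditions: MeLi·LiBr (1.0 equiv), Et2O, rt; then aq. NH4Cl, 0 °C; used as a solution
Reagents that add atoms: none
Why: Selective monodesilylation by methyllithium attack at one silicon gives a lithium acetylide whose negative charge protects the second silyl group, and protonation releases the terminal diyne.

Step 11
Reactants: 15 (2Z)-dec-2-enal; 18 buta-1,3-diyn-1-yl(trimethyl)silane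
Product: 19 (5S,6Z)-1-(trimethylsilyl)tetradeca-6-ene-1,3-diyn-5-ol
Conditions: ZnMe2 (3 equiv), (R,R)-ProPhenol (10 mol %), Ph3P=O (20 mol %), toluene, 4 °C, the diyne in threefold excess; then aq. NH4Cl
Reagents that add atoms: none
Why: Catalytic asymmetric alkynylation of an enal by a diynylzinc species within the dinuclear zinc–ProPhenol complex, in which the ligand fixes the aldehyde face that is attacked and so sets the (S) carbinol under reagent control, while the mild, nearly neutral conditions should keep the Z-alkene.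

Step 12
Reactants: 19 (5S,6Z)-1-(trimethylsilyl)tetradeca-6-ene-1,3-diyn-5-ol
Product: 20 (5S,6Z)-tetradeca-6-ene-1,3-diyn-5-ol
Conditions: K2CO3 (cat.), MeOH, 0 °C; used at once
Reagents that add atoms: none
Why: Methoxide-mediated protodesilylation of the alkynylsilane is fast and leaves the carbinol centre and the Z-alkene untouched.

Step 13
Reactants: 12 S-ethyl 3-[(3S)-2,4-dioxo-3-[(2E,6E)-3,7,11-trimethyldodeca-2,6,10-trien-1-yl]-3,4-dihydro-2H-chromen-3-yl]propanethioate; 20 (5S,6Z)-tetradeca-6-ene-1,3-diyn-5-ol
Product: 21 (3S)-3-[(8S,9Z)-8-hydroxy-3-oxoheptadec-9-ene-4,6-diyn-1-yl]-3-[(2E,6E)-3,7,11-trimethyldodeca-2,6,10-trien-1-yl]-2H-chromene-2,4(3H)-dione (CNP0346147.1)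
Conditions: PdCl2(dppf) (10 mol %), tri(2-furyl)phosphine (25 mol %), CuI (1.7 equiv), Et3N, degassed DMF free of dimethylamine, 50 °C
Reagents that add atoms: none
Why: Pd/Cu thioester–alkyne ketone synthesis (acyl Sonogashira, Fukuyama type), in which zerovalent palladium inserts into the C(acyl)–S bond, the copper acetylide of 20 transmetalates and reductive elimination gives the diynone, while CuI binds the thiolate and the free alcohol, aryl lactone and ring ketone are not acylating or alkynylating partners under these conditions.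

Compound list
1 | cyanoacetic acid | N#CCC(=O)O | starting material
2 | 2-iodophenol | Oc1ccccc1I | starting material
3 | 2-iodophenyl cyanoacetate | N#CCC(=O)Oc1ccccc1I | intermediate
4 | (2E,6E)-farnesyl bromide | BrC/C=C(\C)CC/C=C(\C)CCC=C(C)C | starting material
5 | 2-iodophenyl (4E,8E)-2-cyano-5,9,13-trimethyltetradeca-4,8,12-trienoate | N#CC(C/C=C(\C)CC/C=C(\C)CCC=C(C)C)C(=O)Oc1ccccc1I | intermediate
6 | acrolein | C=CC=O | starting material
7 | 2-iodophenyl (2S,4E,8E)-2-cyano-5,9,13-trimethyl-2-(3-oxopropyl)tetradeca-4,8,12-trienoate | O=CCC[C@@](C#N)(C/C=C(\C)CC/C=C(\C)CCC=C(C)C)C(=O)Oc1ccccc1I | intermediate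
8 | 2-iodophenyl (2S,4E,8E)-2-cyano-2-(3,3-dimethoxypropyl)-5,9,13-trimethyltetradeca-4,8,12-trienoate | COC(OC)CC[C@@](C#N)(C/C=C(\C)CC/C=C(\C)CCC=C(C)C)C(=O)Oc1ccccc1I | intermediate
9 | (3S)-3-(3,3-dimethoxypropyl)-4-imino-3-[(2E,6E)-3,7,11-trimethyldodeca-2,6,10-trien-1-yl]-3,4-dihydro-2H-chromen-2-one | COC(OC)CC[C@@]1(C/C=C(\C)CC/C=C(\C)CCC=C(C)C)C(=O)Oc2ccccc2C1=N | intermediate
10 | 3-[(3S)-2,4-dioxo-3-[(2E,6E)-3,7,11-trimethyldodeca-2,6,10-trien-1-yl]-3,4-dihydro-2H-chromen-3-yl]propanal | O=CCC[C@@]1(C/C=C(\C)CC/C=C(\C)CCC=C(C)C)C(=O)Oc2ccccc2C1=O | intermediate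
11 | 3-[(3S)-2,4-dioxo-3-[(2E,6E)-3,7,11-trimethyldodeca-2,6,10-trien-1-yl]-3,4-dihydro-2H-chromen-3-yl]propanoic acid | OC(=O)CC[C@@]1(C/C=C(\C)CC/C=C(\C)CCC=C(C)C)C(=O)Oc2ccccc2C1=O | intermediate
12 | S-ethyl 3-[(3S)-2,4-dioxo-3-[(2E,6E)-3,7,11-trimethyldodeca-2,6,10-trien-1-yl]-3,4-dihydro-2H-chromen-3-yl]propanethioate | CCSC(=O)CC[C@@]1(C/C=C(\C)CC/C=C(\C)CCC=C(C)C)C(=O)Oc2ccccc2C1=O | intermediate
13 | dec-2-yn-1-ol | CCCCCCCC#CCO | starting material
14 | (2Z)-dec-2-en-1-ol | CCCCCCC/C=C\CO | intermediate
15 | (2Z)-dec-2-enal | CCCCCCC/C=C\C=O | intermediate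
16 | 1,4-bis(trimethylsilyl)buta-1,3-diyne | C[Si](C)(C)C#CC#C[Si](C)(C)C | starting material
17 | lithium 4-(trimethylsilyl)buta-1,3-diyn-1-ide | [Li]C#CC#C[Si](C)(C)C | intermediate
18 | buta-1,3-diyn-1-yl(trimethyl)silane | C#CC#C[Si](C)(C)C | intermediate
19 | (5S,6Z)-1-(trimethylsilyl)tetradeca-6-ene-1,3-diyn-5-ol | CCCCCCC/C=C\[C@H](O)C#CC#C[Si](C)(C)C | intermediate
20 | (5S,6Z)-tetradeca-6-ene-1,3-diyn-5-ol | CCCCCCC/C=C\[C@H](O)C#CC#C | intermediate
21 | (3S)-3-[(8S,9Z)-8-hydroxy-3-oxoheptadec-9-ene-4,6-diyn-1-yl]-3-[(2E,6E)-3,7,11-trimethyldodeca-2,6,10-trien-1-yl]-2H-chromene-2,4(3H)-dione | CCCCCCC/C=C\[C@H](O)C#CC#CC(=O)CC[C@@]1(C/C=C(\C)CC/C=C(\C)CCC=C(C)C)C(=O)Oc2ccccc2C1=O | target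

Total step count: 13. Longest linear sequence: 8 steps (steps 1 to 7, then 13); the diynol branch (steps 8, 9, 11, 12, with step 10 feeding step 11) joins in step 13.

Steps most likely to fail

Step 5 (key ring closure). The arylnickel intermediate may be protonated (protodeiodination) before it inserts, because the aryl ester has to rotate into its s-cis conformer for C4a to reach the nitrile. Reductive cleavage of the activated aryl ester by nickel and zinc is a second risk. Fallback: setting out from 8, Miyaura borylation (B2pin2, PdCl2(dppf), KOAc, 1,4-dioxane, 80 °C) should give the pinacol arylboronate F1. [Rh(OH)(cod)]2 (3 mol %) in 1,4-dioxane–H2O at 80 °C then adds the aryl group of F1 to the nitrile in a redox-neutral 6-exo-dig arylrhodium addition, which needs neither reductant nor aryl halide and forms the same C4a–C4 bond. This gives ketimine 9, and the HCl work-up of step 5 brings the route back at 10.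

Step 3 (quaternary centre). Facial selectivity may be poor or reversed, because the unusually acidic aryl cyano ester can react through a loose ion pair or by uncatalysed background addition, and the flexible farnesyl group offers little steric bias. Fallback: setting out from 5, Et3N (10 mol %) and acrolein in CH2Cl2 at 0 °C give the racemic Michael adduct F2. It is resolved by preparative supercritical-fluid chromatography on an amylose tris(3,5-dimethylphenylcarbamate) phase, and the (S) enantiomer re-enters the route as 7.

Step 13 (final coupling). The terminal diyne may homocouple under copper, amine or thiolate may add to the diynone as it forms, and base may trigger retro-Michael loss of the side chain from C3. Fallback (carbonyl addition and oxidation instead of acyl cross-coupling): setting out from 19, TBSCl and imidazole in DMF give the silyl ether F3, and NIS with catalytic AgNO3 in acetone exchanges the alkynyl silane for iodine to give the iododiyne F4. Setting out from aldehyde 10, Nozaki–Hiyama–Kishi addition of F4 (CrCl2, NiCl2 (cat.), THF, rt) under neutral conditions gives the propargylic alcohol F5 as a mixture of epimers at the new carbinol. It is oxidised without delay (Dess–Martin periodinane, NaHCO3, CH2Cl2) to the silyl-protected diynone F6. HF·pyridine in THF at 0 °C removes the silyl group and returns the route at 21.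

Further compounds
F1 | step 5 | 2-(4,4,5,5-tetramethyl-1,3,2-dioxaborolan-2-yl)phenyl (2S,4E,8E)-2-cyano-2-(3,3-dimethoxypropyl)-5,9,13-trimethyltetradeca-4,8,12-trienoate | COC(OC)CC[C@@](C#N)(C/C=C(\C)CC/C=C(\C)CCC=C(C)C)C(=O)Oc1ccccc1B1OC(C)(C)C(C)(C)O1
F2 | step 3 | 2-iodophenyl (2RS,4E,8E)-2-cyano-5,9,13-trimethyl-2-(3-oxopropyl)tetradeca-4,8,12-trienoate (racemate) | O=CCCC(C#N)(C/C=C(\C)CC/C=C(\C)CCC=C(C)C)C(=O)Oc1ccccc1I
F3 | step 13 | tert-butyl(dimethyl){[(5S,6Z)-1-(trimethylsilyl)tetradeca-6-ene-1,3-diyn-5-yl]oxy}silane | CCCCCCC/C=C\[C@H](O[Si](C)(C)C(C)(C)C)C#CC#C[Si](C)(C)C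
F4 | step 13 | tert-butyl{[(5S,6Z)-1-iodotetradeca-6-ene-1,3-diyn-5-yl]oxy}dimethylsilane | CCCCCCC/C=C\[C@H](O[Si](C)(C)C(C)(C)C)C#CC#CI
F5 | step 13 | (3S)-3-[(8S,9Z)-8-(tert-butyldimethylsilyloxy)-3-hydroxyheptadec-9-ene-4,6-diyn-1-yl]-3-[(2E,6E)-3,7,11-trimethyldodeca-2,6,10-trien-1-yl]-2H-chromene-2,4(3H)-dione (both epimers at the new carbinol) | CCCCCCC/C=C\[C@H](O[Si](C)(C)C(C)(C)C)C#CC#CC(O)CC[C@@]1(C/C=C(\C)CC/C=C(\C)CCC=C(C)C)C(=O)Oc2ccccc2C1=O
F6 | step 13 | (3S)-3-[(8S,9Z)-8-(tert-butyldimethylsilyloxy)-3-oxoheptadec-9-ene-4,6-diyn-1-yl]-3-[(2E,6E)-3,7,11-trimethyldodeca-2,6,10-trien-1-yl]-2H-chromene-2,4(3H)-dione | CCCCCCC/C=C\[C@H](O[Si](C)(C)C(C)(C)C)C#CC#CC(=O)CC[C@@]1(C/C=C(\C)CC/C=C(\C)CCC=C(C)C)C(=O)Oc2ccccc2C1=O
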